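**Strategy.** Everything rests on disconnecting the ring-fusion bond C5–C10 together with C3–C4 of ring A. Ring A carries the contiguous centres C4 (methyl, hydroxymethyl), C5–H and C10–methyl on the edge it shares with ring B; this is exactly the pattern written by an intramolecular Diels–Alder reaction between an (E)-2-methylenal (C4=C5) and an (E)-1-methyl-1,3-diene (C10=C1–C2=C3). One Lewis-acid-promoted cycloaddition of an open-chain trienal therefore closes rings A and B and sets C4, C5 and C10, steered by the preset tether centres C6, C8 and C9. Hydrogenation, a B-alkyl Suzuki coupling with a tartrate-derived bromoalkenyl butenolide and global deprotection complete the target.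

Key step: step 12

Remark (assumption): atoms are numbered as in labdanes (decalin C1–C10, linker C11–C12, side chain C13–C16, hydroxymethyl carbon C18). Compounds 1 and 21 and all reagents named are taken as catalogue items.

Step 1
Reactants: 1 3-(benzyloxy)propanal
Product: 2 ethyl (2E)-5-(benzyloxy)-2-methylpent-2-enoate
Conditions: Ph3P=C(Me)CO2Et, CH2Cl2, rt
Reagents that add atoms: ethyl 2-(triphenylphosphoranylidene)propanoate, CCOC(=O)C(C)=P(c1ccccc1)(c1ccccc1)c1ccccc1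
Why: Wittig olefination with a stabilised α-methyl ylide should give the trisubstituted (E)-enoate, and the neutral conditions spare the β-benzyloxy aldehyde from elimination.

Step 2
Reactants: 2 ethyl (2E)-5-(benzyloxy)-2-methylpent-2-enoate
Product: 3 (2E)-5-(benzyloxy)-2-methylpent-2-en-1-ol
Conditions: i-Bu2AlH, CH2Cl2, −78 °C
Reagents that add atoms: none
Why: DIBAL-H reduces the conjugated ester by 1,2-addition to the allylic alcohol without touching the alkene or the benzyl ether.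

Step 3
Reactants: 3 (2E)-5-(benzyloxy)-2-methylpent-2-en-1-ol
Product: 4 [(2R,3R)-3-[2-(benzyloxy)ethyl]-2-methyloxiran-2-yl]methanol
Conditions: Ti(OiPr)4 (cat.), D-(−)-diethyl tartrate (cat.), t-BuOOH, 4 Å molecular sieves, CH2Cl2, −20 °C
Reagents that add atoms: tert-butyl hydroperoxide, CC(C)(C)OO
Why: Sharpless asymmetric epoxidation, in which the D-(−)-tartrate catalyst should deliver oxygen to the alkene face that gives the (2R,3R) epoxide, fixing C8 and preparing C9.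

Step 4
Reactants: 4 [(2R,3R)-3-[2-(benzyloxy)ethyl]-2-methyloxiran-2-yl]methanol
Product: 5 (2S,3R)-3-[2-(benzyloxy)ethyl]-2-methyl-5-(trimethylsilyl)pent-4-yne-1,2-diol
Conditions: Me3SiC≡CH, n-BuLi, then Et2AlCl, toluene, −78 to 0 °C; then 4, 0 °C to rt
Reagents that add atoms: ethynyltrimethylsilane, C#C[Si](C)(C)C
Why: The diethylalkynylalane binds as the aluminium alkoxide and opens the 2-methyl-2,3-epoxy alcohol at C-3, the only carbon open to backside attack, with inversion, which sets C9 and leaves the C8 tertiary carbinol untouched (regioselective epoxy-alcohol opening).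

Step 5
Reactants: 5 (2S,3R)-3-[2-(benzyloxy)ethyl]-2-methyl-5-(trimethylsilyl)pent-4-yne-1,2-diol
Product: 6 (2S,3R)-3-[2-(benzyloxy)ethyl]-2-methylpent-4-yne-1,2-diol
Conditions: K2CO3 (cat.), MeOH, rt
Reagents that add atoms: none
Why: Mild methanolysis of the C(sp)–Si bond frees the terminal alkyne needed for carbometalation.

Step 6
Reactants: 6 (2S,3R)-3-[2-(benzyloxy)ethyl]-2-methylpent-4-yne-1,2-diol
Product: 8 (2S,3R,4E)-3-[2-(benzyloxy)ethyl]-2,4-dimethylhepta-4,6-diene-1,2-diol, via alkenylalane 7 (not isolated)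
Conditions: AlMe3 (excess), Cp2ZrCl2 (cat.), CH2Cl2, 0 °C to rt; then CH2=CHBr, ZnCl2, Pd(PPh3)4 (cat.), THF, rt
Reagents that add atoms: trimethylaluminium, C[Al](C)C; vinyl bromide, C=CBr
Why: Negishi zirconium-catalysed carboalumination adds methyl and aluminium syn across the terminal alkyne with methyl on the internal carbon, and palladium-catalysed coupling of the alkenylalane with vinyl bromide proceeds with retention to give the (E)-1-methyl-1,3-diene.

Step 7
Reactants: 8 (2S,3R,4E)-3-[2-(benzyloxy)ethyl]-2,4-dimethylhepta-4,6-diene-1,2-diol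
Product: 10 (2S)-2-[(3R,4E)-1-(benzyloxy)-4-methylhepta-4,6-dien-3-yl]-2-methyloxirane, via monotosylate 9 (not isolated)
Conditions: NaH, 1-(p-toluenesulfonyl)imidazole, THF, 0 °C to rt
Reagents that add atoms: none
Why: The primary alkoxide is sulfonylated selectively and the tertiary alkoxide then displaces the tosylate (one-pot Williamson-type epoxide closure), with no change at C8.

Step 8
Reactants: 10 (2S)-2-[(3R,4E)-1-(benzyloxy)-4-methylhepta-4,6-dien-3-yl]-2-methyloxirane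
Product: 11 (4R,5R,6E)-5-[2-(benzyloxy)ethyl]-4-hydroxy-4,6-dimethylnona-6,8-dienenitrile
Conditions: MeCN, n-BuLi, THF, −78 °C to rt; then H2O
Reagents that add atoms: acetonitrile, CC#N
Why: Lithioacetonitrile opens the 2,2-disubstituted epoxide at its unhindered CH2 carbon (SN2), adding C5 and C6 and regenerating the C8 tertiary alcohol with its configuration intact.

Step 9
Reactants: 11 (4R,5R,6E)-5-[2-(benzyloxy)ethyl]-4-hydroxy-4,6-dimethylnona-6,8-dienenitrile
Product: 12 (4R,5R,6E)-5-[2-(benzyloxy)ethyl]-4,6-dimethyl-4-[(triethylsilyl)oxy]nona-6,8-dienenitrile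
Conditions: Et3SiOTf, 2,6-lutidine, CH2Cl2, −78 to 0 °C
Reagents that add atoms: triethylsilyl trifluoromethanesulfonate, CC[Si](CC)(CC)OS(=O)(=O)C(F)(F)F
Why: The silyl triflate silylates the hindered tertiary alcohol so that the later aldehyde cannot close to a lactol.

Step 10
Reactants: 12 (4R,5R,6E)-5-[2-(benzyloxy)ethyl]-4,6-dimethyl-4-[(triethylsilyl)oxy]nona-6,8-dienenitrile
Product: 13 (4R,5R,6E)-5-[2-(benzyloxy)ethyl]-4,6-dimethyl-4-[(triethylsilyl)oxy]nona-6,8-dienal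
Conditions: i-Bu2AlH, CH2Cl2, −78 °C; then aq. Rochelle salt
Reagents that add atoms: water, O
Why: DIBAL-H adds once to the nitrile to give the N-aluminoimine, which is hydrolysed on work-up to the aldehyde.

Step 11
Reactants: 13 (4R,5R,6E)-5-[2-(benzyloxy)ethyl]-4,6-dimethyl-4-[(triethylsilyl)oxy]nona-6,8-dienal
Product: 15 (2E,4S,6R,7R,8E)-7-[2-(benzyloxy)ethyl]-2,6,8-trimethyl-1-oxo-6-[(triethylsilyl)oxy]undeca-2,8,10-trien-4-yl benzoate, via benzoyloxy aldehyde 14 (not isolated)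
Conditions: (S)-α,α-diphenylprolinol trimethylsilyl ether (20 mol %), (PhCO2)2, hydroquinone (cat.), THF, 0 °C to rt; then Ph3P=C(Me)CHO, toluene, 40 °C
Reagents that add atoms: dibenzoyl peroxide, O=C(OOC(=O)c1ccccc1)c1ccccc1; 2-(triphenylphosphoranylidene)propanal, CC(C=O)=P(c1ccccc1)(c1ccccc1)c1ccccc1
Why: Enamine catalysis (organocatalytic α-benzoyloxylation of an aldehyde) should place the benzoate on the unshielded enamine face to set C6 (S) under catalyst control, and the sensitive α-acyloxy aldehyde is trapped at once by an (E)-selective Wittig reaction with the stabilised formyl ylide.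

Step 12
Reactants: 15 (2E,4S,6R,7R,8E)-7-[2-(benzyloxy)ethyl]-2,6,8-trimethyl-1-oxo-6-[(triethylsilyl)oxy]undeca-2,8,10-trien-4-yl benzoate
Product: 16 (1S,3R,4R,4aS,8R,8aR)-4-[2-(benzyloxy)ethyl]-8-formyl-3,4a,8-trimethyl-3-[(triethylsilyl)oxy]-1,2,3,4,4a,7,8,8a-octahydronaphthalen-1-yl benzoate
Conditions: Me2AlCl (2 equiv), CH2Cl2, −78 to −20 °C
Reagents that add atoms: none
Why: Me2AlCl binds the aldehyde of the (E)-2-methylenal and lowers its LUMO, so the tethered (E)-1-methyl-1,3-diene adds in a concerted, asynchronous, normal-demand intramolecular [4+2] cycloaddition, the well-known type 1 intramolecular Diels–Alder reaction of 2,8,10-undecatrienals to trans-decalins. Ring A (C1–C5, C10) closes in the cycloaddition mode through the new C5–C10 and C3–C4 bonds, and ring B (C5–C10) closes in the fused mode through the chair-like four-atom tether C6–C9. C4 follows from the E geometry of the dienophile (its methyl is cis to C6, so both lie exo) and from the endo position of the Lewis-acid-bound formyl group, which should place the C4 methyl cis and the formyl group trans to the C10 methyl. C5 and C10 (trans ring fusion) follow from the same endo transition state, in which the E diene holds C9 outside and its methyl inside and the tether lies anti across the forming C5–C10 bond. The face is fixed by the three tether centres acting together: A(1,3) strain with the C4 methyl holds C6–H in the enal plane and the benzoate equatorial, the C9 side chain sits equatorial and the C8 methyl axial as in the product. The step needs endo over exo selectivity, which the Lewis acid should secure, and a low temperature, which avoids a competing 1,5-hydrogen shift of the cis-methyl diene.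

Step 13
Reactants: 16 (1S,3R,4R,4aS,8R,8aR)-4-[2-(benzyloxy)ethyl]-8-formyl-3,4a,8-trimethyl-3-[(triethylsilyl)oxy]-1,2,3,4,4a,7,8,8a-octahydronaphthalen-1-yl benzoate
Product: 17 (1S,3R,4R,4aS,8R,8aR)-4-[2-(benzyloxy)ethyl]-8-(hydroxymethyl)-3,4a,8-trimethyl-3-[(triethylsilyl)oxy]-1,2,3,4,4a,7,8,8a-octahydronaphthalen-1-ol
Conditions: LiAlH4, THF, 0 °C
Reagents that add atoms: none
Why: LiAlH4 reduces the neopentyl aldehyde to the C18 alcohol and cleaves the benzoate in the same operation, leaving the silyl ether, the benzyl ether and the ring alkene.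

Step 14
Reactants: 17 (1S,3R,4R,4aS,8R,8aR)-4-[2-(benzyloxy)ethyl]-8-(hydroxymethyl)-3,4a,8-trimethyl-3-[(triethylsilyl)oxy]-1,2,3,4,4a,7,8,8a-octahydronaphthalen-1-ol
Product: 18 (1S,3R,4R,4aS,8R,8aR)-4-[2-(benzyloxy)ethyl]-3,4a,8-trimethyl-1,3-bis[(triethylsilyl)oxy]-8-{[(triethylsilyl)oxy]methyl}-1,2,3,4,4a,7,8,8a-octahydronaphthalene
Conditions: Et3SiOTf (2.5 equiv), 2,6-lutidine, CH2Cl2, 0 °C
Reagents that add atoms: triethylsilyl trifluoromethanesulfonate, CC[Si](CC)(CC)OS(=O)(=O)C(F)(F)F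
Why: The silyl triflate protects the primary C18 and the hindered equatorial C6 hydroxyl groups so that the later organolithium step meets no acidic proton.

Step 15
Reactants: 18 (1S,3R,4R,4aS,8R,8aR)-4-[2-(benzyloxy)ethyl]-3,4a,8-trimethyl-1,3-bis[(triethylsilyl)oxy]-8-{[(triethylsilyl)oxy]methyl}-1,2,3,4,4a,7,8,8a-octahydronaphthalene
Product: 19 2-[(1R,2R,4S,4aR,5R,8aS)-2,5,8a-trimethyl-2,4-bis[(triethylsilyl)oxy]-5-{[(triethylsilyl)oxy]methyl}decahydronaphthalen-1-yl]ethan-1-ol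
Conditions: H2 (1 atm), Pd/C, EtOAc, rt
Reagents that add atoms: none
Why: Heterogeneous hydrogenation saturates the C1=C2 alkene (no new stereocentre) and hydrogenolyses the benzyl ether in one operation, while ethyl acetate as solvent keeps the triethylsilyl ethers.

Step 16
Reactants: 19 2-[(1R,2R,4S,4aR,5R,8aS)-2,5,8a-trimethyl-2,4-bis[(triethylsilyl)oxy]-5-{[(triethylsilyl)oxy]methyl}decahydronaphthalen-1-yl]ethan-1-ol
Product: 20 (1R,2R,4S,4aR,5R,8aS)-1-(2-iodoethyl)-2,5,8a-trimethyl-2,4-bis[(triethylsilyl)oxy]-5-{[(triethylsilyl)oxy]methyl}decahydronaphthalene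
Conditions: I2, PPh3, imidazole, CH2Cl2, 0 °C
Reagents that add atoms: iodine, II
Why: Appel-type iodination converts the unhindered primary alcohol into the iodide by SN2 displacement of the oxyphosphonium group.

Step 17
Reactants: 21 dimethyl (4R,5R)-2,2-dimethyl-1,3-dioxolane-4,5-dicarboxylate
Product: 22 methyl (4R,5S)-5-(hydroxymethyl)-2,2-dimethyl-1,3-dioxolane-4-carboxylate
Conditions: NaBH4 (0.6 equiv), MeOH, 0 °C
Reagents that add atoms: none
Why: Sodium borohydride reduces α-alkoxy esters, and a limiting amount reduces one of the two homotopic ester groups of the C2-symmetric diester, whose stereocentres (C14, C15) come unchanged from L-tartaric acid.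

Step 18
Reactants: 22 methyl (4R,5S)-5-(hydroxymethyl)-2,2-dimethyl-1,3-dioxolane-4-carboxylate
Product: 23 methyl (4R,5R)-5-formyl-2,2-dimethyl-1,3-dioxolane-4-carboxylate
Conditions: Dess–Martin periodinane, NaHCO3, CH2Cl2, 0 °C to rt
Reagents that add atoms: none
Why: Dess–Martin oxidation under buffered, non-basic conditions should give the α-alkoxy aldehyde without epimerisation.

Step 19
Reactants: 23 methyl (4R,5R)-5-formyl-2,2-dimethyl-1,3-dioxolane-4-carboxylate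
Product: 24 methyl (4R,5S)-5-ethynyl-2,2-dimethyl-1,3-dioxolane-4-carboxylate
Conditions: dimethyl (1-diazo-2-oxopropyl)phosphonate, K2CO3, MeOH, 0 °C to rt
Reagents that add atoms: dimethyl (1-diazo-2-oxopropyl)phosphonate, COP(=O)(OC)C(=[N+]=[N-])C(C)=O
Why: Seyferth–Gilbert homologation with the Ohira–Bestmann reagent turns the aldehyde into the terminal alkyne under mild base, and the trans-dioxolane is the thermodynamic arrangement, so the stereocentres should hold.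

Step 20
Reactants: 24 methyl (4R,5S)-5-ethynyl-2,2-dimethyl-1,3-dioxolane-4-carboxylate
Product: 26 methyl (4R,5R)-5-(1-bromoethenyl)-2,2-dimethyl-1,3-dioxolane-4-carboxylate, via bromoalkenylborane 25 (not isolated)
Conditions: B-bromo-9-BBN, CH2Cl2, 0 °C; then AcOH
Reagents that add atoms: 9-bromo-9-borabicyclo[3.3.1]nonane, BrB1C2CCCC1CCC2
Why: Haloboration adds boron and bromine syn across the terminal alkyne with bromine on the internal carbon, and protonolysis of the C–B bond with acetic acid leaves the 2-bromo-1-alkene.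

Step 21
Reactants: 26 methyl (4R,5R)-5-(1-bromoethenyl)-2,2-dimethyl-1,3-dioxolane-4-carboxylate
Product: 27 (4R,5R)-5-(1-bromoethenyl)-2,2-dimethyl-1,3-dioxolane-4-carbaldehyde
Conditions: i-Bu2AlH, CH2Cl2, −78 °C
Reagents that add atoms: none
Why: At −78 °C the tetrahedral aluminium hemiacetal of the α-alkoxy ester is stable, so DIBAL-H stops at the aldehyde.

Step 22
Reactants: 27 (4R,5R)-5-(1-bromoethenyl)-2,2-dimethyl-1,3-dioxolane-4-carbaldehyde
Product: 28 methyl (4R)-4-[(4S,5R)-5-(1-bromoethenyl)-2,2-dimethyl-1,3-dioxolan-4-yl]-4-hydroxybut-2-ynoate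
Conditions: HC≡CCO2Me, Me2Zn, ProPhenol ligand (cat., enantiomer chosen for Re-face delivery), Ph3PO (cat.), toluene, 0 °C
Reagents that add atoms: methyl propiolate, C#CC(=O)OC
Why: Zinc–ProPhenol-catalysed asymmetric alkynylation should add the zinc acetylide of methyl propiolate to the Re face of the aldehyde under catalyst control, setting C16 (R) syn to the neighbouring dioxolane oxygen.

Step 23
Reactants: 28 methyl (4R)-4-[(4S,5R)-5-(1-bromoethenyl)-2,2-dimethyl-1,3-dioxolan-4-yl]-4-hydroxybut-2-ynoate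
Product: 30 (5R)-5-[(4S,5R)-5-(1-bromoethenyl)-2,2-dimethyl-1,3-dioxolan-4-yl]-4-methylfuran-2(5H)-one, via hydroxy Z-enoate 29 (not isolated)
Conditions: Me2CuLi (from CuI and MeLi), THF, −78 °C; then aq. NH4Cl, rt
Reagents that add atoms: lithium dimethylcuprate, [Li+].C[Cu-]C
Why: The cuprate adds methyl and copper syn across the ynoate (conjugate addition to a 4-hydroxy-2-ynoate), which places the carbinol cis to the ester so that the Z-hydroxy enoate lactonises to the β-methylbutenolide with C16 unchanged, while the vinyl bromide should be inert at −78 °C.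

Step 24
Reactants: 20 (1R,2R,4S,4aR,5R,8aS)-1-(2-iodoethyl)-2,5,8a-trimethyl-2,4-bis[(triethylsilyl)oxy]-5-{[(triethylsilyl)oxy]methyl}decahydronaphthalene; 30 (5R)-5-[(4S,5R)-5-(1-bromoethenyl)-2,2-dimethyl-1,3-dioxolan-4-yl]-4-methylfuran-2(5H)-one
Product: 33 (5R)-5-[(4R,5S)-2,2-dimethyl-5-{4-[(1R,2R,4S,4aR,5R,8aS)-2,5,8a-trimethyl-2,4-bis[(triethylsilyl)oxy]-5-{[(triethylsilyl)oxy]methyl}decahydronaphthalen-1-yl]but-1-en-2-yl}-1,3-dioxolan-4-yl]-4-methylfuran-2(5H)-one, via alkyllithium 31 (not isolated), via borate 32 (not isolated)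
Conditions: 20, t-BuLi (2.1 equiv), Et2O, −78 °C; B-methoxy-9-BBN, THF, −78 °C to rt; then 30, PdCl2(dppf) (cat.), AsPh3, aq. K3PO4, DMF, rt
Reagents that add atoms: none
Why: Lithium–iodine exchange and trapping with B-methoxy-9-BBN give the alkylborate, which undergoes B-alkyl Suzuki–Miyaura coupling with the 2-bromoalkene to form the C12–C13 bond and the 1,1-disubstituted alkene without touching any stereocentre.

Step 25
Reactants: 33 (5R)-5-[(4R,5S)-2,2-dimethyl-5-{4-[(1R,2R,4S,4aR,5R,8aS)-2,5,8a-trimethyl-2,4-bis[(triethylsilyl)oxy]-5-{[(triethylsilyl)oxy]methyl}decahydronaphthalen-1-yl]but-1-en-2-yl}-1,3-dioxolan-4-yl]-4-methylfuran-2(5H)-one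
Product: 34 (5R)-5-[(1R,2S)-1,2-dihydroxy-3-methylidene-5-[(1R,2R,4S,4aR,5R,8aS)-2,4-dihydroxy-5-(hydroxymethyl)-2,5,8a-trimethyldecahydronaphthalen-1-yl]pentyl]-4-methylfuran-2(5H)-one (CNP0301623.1)
Conditions: 1 M aq. HCl, THF, rt
Reagents that add atoms: none
Why: Dilute aqueous acid should hydrolyse the three triethylsilyl ethers and the isopropylidene acetal without dehydrating the tertiary alcohol or opening the butenolide.

**Compound list**

1 | 3-(benzyloxy)propanal | O=CCCOCc1ccccc1 | starting material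
2 | ethyl (2E)-5-(benzyloxy)-2-methylpent-2-enoate | CCOC(=O)/C(C)=C/CCOCc1ccccc1 | intermediate
3 | (2E)-5-(benzyloxy)-2-methylpent-2-en-1-ol | OC/C(C)=C/CCOCc1ccccc1 | intermediate
4 | [(2R,3R)-3-[2-(benzyloxy)ethyl]-2-methyloxiran-2-yl]methanol | OC[C@@]1(C)O[C@@H]1CCOCc1ccccc1 | intermediate
5 | (2S,3R)-3-[2-(benzyloxy)ethyl]-2-methyl-5-(trimethylsilyl)pent-4-yne-1,2-diol | OC[C@@](C)(O)[C@H](CCOCc1ccccc1)C#C[Si](C)(C)C | intermediate
6 | (2S,3R)-3-[2-(benzyloxy)ethyl]-2-methylpent-4-yne-1,2-diol | OC[C@@](C)(O)[C@H](CCOCc1ccccc1)C#C | intermediate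
7 | dimethyl[(1E,3R,4S)-3-[2-(benzyloxy)ethyl]-4,5-dihydroxy-2,4-dimethylpent-1-en-1-yl]alane (hydroxyl groups bound as aluminium alkoxides in the flask) | OC[C@@](C)(O)[C@H](CCOCc1ccccc1)/C(C)=C/[Al](C)C | intermediate
8 | (2S,3R,4E)-3-[2-(benzyloxy)ethyl]-2,4-dimethylhepta-4,6-diene-1,2-diol | OC[C@@](C)(O)[C@H](CCOCc1ccccc1)/C(C)=C/C=C | intermediate
9 | (2S,3R,4E)-3-[2-(benzyloxy)ethyl]-2-hydroxy-2,4-dimethylhepta-4,6-dien-1-yl 4-methylbenzenesulfonate | Cc1ccc(cc1)S(=O)(=O)OC[C@@](C)(O)[C@H](CCOCc1ccccc1)/C(C)=C/C=C | intermediate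
10 | (2S)-2-[(3R,4E)-1-(benzyloxy)-4-methylhepta-4,6-dien-3-yl]-2-methyloxirane | C[C@@]1(CO1)[C@H](CCOCc1ccccc1)/C(C)=C/C=C | intermediate
11 | (4R,5R,6E)-5-[2-(benzyloxy)ethyl]-4-hydroxy-4,6-dimethylnona-6,8-dienenitrile | N#CCC[C@@](C)(O)[C@H](CCOCc1ccccc1)/C(C)=C/C=C | intermediate
12 | (4R,5R,6E)-5-[2-(benzyloxy)ethyl]-4,6-dimethyl-4-[(triethylsilyl)oxy]nona-6,8-dienenitrile | N#CCC[C@@](C)(O[Si](CC)(CC)CC)[C@H](CCOCc1ccccc1)/C(C)=C/C=C | intermediate
13 | (4R,5R,6E)-5-[2-(benzyloxy)ethyl]-4,6-dimethyl-4-[(triethylsilyl)oxy]nona-6,8-dienal | O=CCC[C@@](C)(O[Si](CC)(CC)CC)[C@H](CCOCc1ccccc1)/C(C)=C/C=C | intermediate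
14 | (2S,4R,5R,6E)-5-[2-(benzyloxy)ethyl]-4,6-dimethyl-1-oxo-4-[(triethylsilyl)oxy]nona-6,8-dien-2-yl benzoate | O=C[C@@H](OC(=O)c1ccccc1)C[C@@](C)(O[Si](CC)(CC)CC)[C@H](CCOCc1ccccc1)/C(C)=C/C=C | intermediate
15 | (2E,4S,6R,7R,8E)-7-[2-(benzyloxy)ethyl]-2,6,8-trimethyl-1-oxo-6-[(triethylsilyl)oxy]undeca-2,8,10-trien-4-yl benzoate | O=C/C(C)=C/[C@@H](OC(=O)c1ccccc1)C[C@@](C)(O[Si](CC)(CC)CC)[C@H](CCOCc1ccccc1)/C(C)=C/C=C | intermediate
16 | (1S,3R,4R,4aS,8R,8aR)-4-[2-(benzyloxy)ethyl]-8-formyl-3,4a,8-trimethyl-3-[(triethylsilyl)oxy]-1,2,3,4,4a,7,8,8a-octahydronaphthalen-1-yl benzoate | c1ccccc1COCC[C@@H]1[C@@]2(C)C=CC[C@@](C)(C=O)[C@@H]2[C@@H](OC(=O)c3ccccc3)C[C@@]1(C)O[Si](CC)(CC)CC | intermediate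
17 | (1S,3R,4R,4aS,8R,8aR)-4-[2-(benzyloxy)ethyl]-8-(hydroxymethyl)-3,4a,8-trimethyl-3-[(triethylsilyl)oxy]-1,2,3,4,4a,7,8,8a-octahydronaphthalen-1-ol | c1ccccc1COCC[C@@H]1[C@@]2(C)C=CC[C@@](C)(CO)[C@@H]2[C@@H](O)C[C@@]1(C)O[Si](CC)(CC)CC | intermediate
18 | (1S,3R,4R,4aS,8R,8aR)-4-[2-(benzyloxy)ethyl]-3,4a,8-trimethyl-1,3-bis[(triethylsilyl)oxy]-8-{[(triethylsilyl)oxy]methyl}-1,2,3,4,4a,7,8,8a-octahydronaphthalene | c1ccccc1COCC[C@@H]1[C@@]2(C)C=CC[C@@](C)(CO[Si](CC)(CC)CC)[C@@H]2[C@@H](O[Si](CC)(CC)CC)C[C@@]1(C)O[Si](CC)(CC)CC | intermediate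
19 | 2-[(1R,2R,4S,4aR,5R,8aS)-2,5,8a-trimethyl-2,4-bis[(triethylsilyl)oxy]-5-{[(triethylsilyl)oxy]methyl}decahydronaphthalen-1-yl]ethan-1-ol | OCC[C@@H]1[C@@]2(C)CCC[C@@](C)(CO[Si](CC)(CC)CC)[C@@H]2[C@@H](O[Si](CC)(CC)CC)C[C@@]1(C)O[Si](CC)(CC)CC | intermediate
20 | (1R,2R,4S,4aR,5R,8aS)-1-(2-iodoethyl)-2,5,8a-trimethyl-2,4-bis[(triethylsilyl)oxy]-5-{[(triethylsilyl)oxy]methyl}decahydronaphthalene | ICC[C@@H]1[C@@]2(C)CCC[C@@](C)(CO[Si](CC)(CC)CC)[C@@H]2[C@@H](O[Si](CC)(CC)CC)C[C@@]1(C)O[Si](CC)(CC)CC | intermediate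
21 | dimethyl (4R,5R)-2,2-dimethyl-1,3-dioxolane-4,5-dicarboxylate | COC(=O)[C@@H]1OC(C)(C)O[C@H]1C(=O)OC | starting material
22 | methyl (4R,5S)-5-(hydroxymethyl)-2,2-dimethyl-1,3-dioxolane-4-carboxylate | OC[C@@H]1OC(C)(C)O[C@H]1C(=O)OC | intermediate
23 | methyl (4R,5R)-5-formyl-2,2-dimethyl-1,3-dioxolane-4-carboxylate | O=C[C@@H]1OC(C)(C)O[C@H]1C(=O)OC | intermediate
24 | methyl (4R,5S)-5-ethynyl-2,2-dimethyl-1,3-dioxolane-4-carboxylate | C#C[C@@H]1OC(C)(C)O[C@H]1C(=O)OC | intermediate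
25 | methyl (4R,5R)-5-[(Z)-2-(9-borabicyclo[3.3.1]nonan-9-yl)-1-bromoethenyl]-2,2-dimethyl-1,3-dioxolane-4-carboxylate | Br/C(=C\B1C2CCCC1CCC2)[C@@H]1OC(C)(C)O[C@H]1C(=O)OC | intermediate
26 | methyl (4R,5R)-5-(1-bromoethenyl)-2,2-dimethyl-1,3-dioxolane-4-carboxylate | C=C(Br)[C@@H]1OC(C)(C)O[C@H]1C(=O)OC | intermediate
27 | (4R,5R)-5-(1-bromoethenyl)-2,2-dimethyl-1,3-dioxolane-4-carbaldehyde | C=C(Br)[C@@H]1OC(C)(C)O[C@H]1C=O | intermediate
28 | methyl (4R)-4-[(4S,5R)-5-(1-bromoethenyl)-2,2-dimethyl-1,3-dioxolan-4-yl]-4-hydroxybut-2-ynoate | C=C(Br)[C@@H]1OC(C)(C)O[C@H]1[C@H](O)C#CC(=O)OC | intermediate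
29 | methyl (2Z,4R)-4-[(4S,5R)-5-(1-bromoethenyl)-2,2-dimethyl-1,3-dioxolan-4-yl]-4-hydroxy-3-methylbut-2-enoate | C=C(Br)[C@@H]1OC(C)(C)O[C@H]1[C@H](O)/C(C)=C\C(=O)OC | intermediate
30 | (5R)-5-[(4S,5R)-5-(1-bromoethenyl)-2,2-dimethyl-1,3-dioxolan-4-yl]-4-methylfuran-2(5H)-one | C=C(Br)[C@@H]1OC(C)(C)O[C@H]1[C@@H]1OC(=O)C=C1C | intermediate
31 | {2-[(1R,2R,4S,4aR,5R,8aS)-2,5,8a-trimethyl-2,4-bis[(triethylsilyl)oxy]-5-{[(triethylsilyl)oxy]methyl}decahydronaphthalen-1-yl]ethyl}lithium | [Li]CC[C@@H]1[C@@]2(C)CCC[C@@](C)(CO[Si](CC)(CC)CC)[C@@H]2[C@@H](O[Si](CC)(CC)CC)C[C@@]1(C)O[Si](CC)(CC)CC | intermediate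
32 | lithium B-methoxy-B-{2-[(1R,2R,4S,4aR,5R,8aS)-2,5,8a-trimethyl-2,4-bis[(triethylsilyl)oxy]-5-{[(triethylsilyl)oxy]methyl}decahydronaphthalen-1-yl]ethyl}-9-borabicyclo[3.3.1]nonan-9-uide | [Li+].CO[B-]1(CC[C@@H]2[C@@]3(C)CCC[C@@](C)(CO[Si](CC)(CC)CC)[C@@H]3[C@@H](O[Si](CC)(CC)CC)C[C@@]2(C)O[Si](CC)(CC)CC)C2CCCC1CCC2 | intermediate
33 | (5R)-5-[(4R,5S)-2,2-dimethyl-5-{4-[(1R,2R,4S,4aR,5R,8aS)-2,5,8a-trimethyl-2,4-bis[(triethylsilyl)oxy]-5-{[(triethylsilyl)oxy]methyl}decahydronaphthalen-1-yl]but-1-en-2-yl}-1,3-dioxolan-4-yl]-4-methylfuran-2(5H)-one | C=C(CC[C@@H]1[C@@]2(C)CCC[C@@](C)(CO[Si](CC)(CC)CC)[C@@H]2[C@@H](O[Si](CC)(CC)CC)C[C@@]1(C)O[Si](CC)(CC)CC)[C@@H]1OC(C)(C)O[C@H]1[C@@H]1OC(=O)C=C1C | intermediate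
34 | (5R)-5-[(1R,2S)-1,2-dihydroxy-3-methylidene-5-[(1R,2R,4S,4aR,5R,8aS)-2,4-dihydroxy-5-(hydroxymethyl)-2,5,8a-trimethyldecahydronaphthalen-1-yl]pentyl]-4-methylfuran-2(5H)-one (CNP0301623.1) | C=C(CC[C@@H]1[C@@]2(C)CCC[C@@](C)(CO)[C@@H]2[C@@H](O)C[C@@]1(C)O)[C@H](O)[C@@H](O)[C@@H]1OC(=O)C=C1C | target

**Counts.** Total step count: 25. Longest linear sequence: 18 steps (steps 1–16, 24 and 25).

**Steps most likely to fail**

Step 12. The cycloaddition may lose endo preference, which would give the cis-fused adduct epimeric at C4, or the Lewis acid may strip the tertiary silyl ether before the ring closes. The fallback drops the Lewis acid and changes the activating group. It sets out from 13: the same organocatalytic benzoyloxylation is followed by a Wittig reaction with methyl 2-(triphenylphosphoranylidene)propanoate to give methyl (2E,4S,6R,7R,8E)-4-(benzoyloxy)-7-[2-(benzyloxy)ethyl]-2,6,8-trimethyl-6-[(triethylsilyl)oxy]undeca-2,8,10-trienoate F1. This is cyclised thermally (toluene, BHT, 150 °C, sealed tube) to methyl (1R,4aS,5R,6R,8S,8aR)-8-(benzoyloxy)-5-[2-(benzyloxy)ethyl]-1,4a,6-trimethyl-6-[(triethylsilyl)oxy]-1,2,4a,5,6,7,8,8a-octahydronaphthalene-1-carboxylate F2, where the equatorial benzoate and side chain should still favour the chair-like trans transition state. LiAlH4 then reduces ester and benzoate together, and the fallback comes back to the route at 17.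

Step 22. The catalyst must override the Felkin–Anh bias of the α-alkoxy aldehyde, so facial selectivity may erode in a mismatched pairing. The fallback replaces catalyst control by substrate-controlled reduction and sets out from 27. LiC≡CSiMe3 (THF, −78 °C) gives the epimeric 1-[(4S,5R)-5-(1-bromoethenyl)-2,2-dimethyl-1,3-dioxolan-4-yl]-3-(trimethylsilyl)prop-2-yn-1-ols F3. Dess–Martin oxidation gives 1-[(4R,5R)-5-(1-bromoethenyl)-2,2-dimethyl-1,3-dioxolan-4-yl]-3-(trimethylsilyl)prop-2-yn-1-one F4. The bulky, non-chelating hydride LiBH(s-Bu)3 (THF, −78 °C) should then give, by Felkin–Anh attack, the syn alcohol (1R)-1-[(4S,5R)-5-(1-bromoethenyl)-2,2-dimethyl-1,3-dioxolan-4-yl]-3-(trimethylsilyl)prop-2-yn-1-ol F5. K2CO3 in MeOH gives (1R)-1-[(4S,5R)-5-(1-bromoethenyl)-2,2-dimethyl-1,3-dioxolan-4-yl]prop-2-yn-1-ol F6. Copper-catalysed anti-carbomagnesiation of this propargylic alcohol (MeMgCl, CuI cat., THF) followed by CO2 and acidic work-up closes the butenolide, and the fallback comes back to the route at 30.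

Step 20. The Lewis-acidic haloborane may cleave the isopropylidene acetal in competition with bromoboration of the alkyne. The fallback uses neutral hydrometalation and sets out from 24. Molybdenum-catalysed α-selective hydrostannation (Bu3SnH, Mo(CO)3(CNtBu)3 cat., THF, 55 °C) gives methyl (4R,5R)-2,2-dimethyl-5-[1-(tributylstannyl)ethenyl]-1,3-dioxolane-4-carboxylate F7. Bromodestannylation (Br2, CH2Cl2, −78 °C) then comes back to the route at 26.

**Further compounds**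

F1 | step 12 | methyl (2E,4S,6R,7R,8E)-4-(benzoyloxy)-7-[2-(benzyloxy)ethyl]-2,6,8-trimethyl-6-[(triethylsilyl)oxy]undeca-2,8,10-trienoate | COC(=O)/C(C)=C/[C@@H](OC(=O)c1ccccc1)C[C@@](C)(O[Si](CC)(CC)CC)[C@H](CCOCc1ccccc1)/C(C)=C/C=C
F2 | step 12 | methyl (1R,4aS,5R,6R,8S,8aR)-8-(benzoyloxy)-5-[2-(benzyloxy)ethyl]-1,4a,6-trimethyl-6-[(triethylsilyl)oxy]-1,2,4a,5,6,7,8,8a-octahydronaphthalene-1-carboxylate | c1ccccc1COCC[C@@H]1[C@@]2(C)C=CC[C@@](C)(C(=O)OC)[C@@H]2[C@@H](OC(=O)c3ccccc3)C[C@@]1(C)O[Si](CC)(CC)CC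
F3 | step 22 | 1-[(4S,5R)-5-(1-bromoethenyl)-2,2-dimethyl-1,3-dioxolan-4-yl]-3-(trimethylsilyl)prop-2-yn-1-ol (both C1 epimers) | C=C(Br)[C@@H]1OC(C)(C)O[C@H]1C(O)C#C[Si](C)(C)C
F4 | step 22 | 1-[(4R,5R)-5-(1-bromoethenyl)-2,2-dimethyl-1,3-dioxolan-4-yl]-3-(trimethylsilyl)prop-2-yn-1-one | C=C(Br)[C@@H]1OC(C)(C)O[C@H]1C(=O)C#C[Si](C)(C)C
F5 | step 22 | (1R)-1-[(4S,5R)-5-(1-bromoethenyl)-2,2-dimethyl-1,3-dioxolan-4-yl]-3-(trimethylsilyl)prop-2-yn-1-ol | C=C(Br)[C@@H]1OC(C)(C)O[C@H]1[C@H](O)C#C[Si](C)(C)C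
F6 | step 22 | (1R)-1-[(4S,5R)-5-(1-bromoethenyl)-2,2-dimethyl-1,3-dioxolan-4-yl]prop-2-yn-1-ol | C=C(Br)[C@@H]1OC(C)(C)O[C@H]1[C@H](O)C#C
F7 | step 20 | methyl (4R,5R)-2,2-dimethyl-5-[1-(tributylstannyl)ethenyl]-1,3-dioxolane-4-carboxylate | C=C([Sn](CCCC)(CCCC)CCCC)[C@@H]1OC(C)(C)O[C@H]1C(=O)OC
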